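**Plan**
- Retrosynthesis: after the two MOM groups, the TBS group and the 5-O-methyl group are taken off, ring A is cut at C8–C7 and C4a–C5, then the C2–C1' biaryl bond, then the C2''–C3'' bond of the side chain.
- Enabling feature: C5, C6 and C7 of ring A carry O, OMe, O, the pattern of one methoxymalonyl unit; C8, C8a and C4a are the methyl carbon, C6 and C5 of a 2-aryl-3-alkoxy-6-methyl-4-pyranone (ring C with ring B attached), which is a masked 1,3,5-tricarbonyl chain.
- Forward: ring C comes from kojic acid (deoxygenation, bromination, MOM ether) and ring B from 5-bromo-2-methoxyphenylacetic acid (Weinreb amide, isopropenyl Grignard, reduction, TBS ether, borylation); a Suzuki coupling joins B to C.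
- Ring A is the only ring made: the silyl dienol ether of the methylpyranone is acylated twice by methoxymalonyl dichloride in a [3+3] benzannulation; 7-O-MOM protection, 5-O-methylation and acid deprotection finish the route.
- Stereochemistry: the single stereocentre C2'' (R) comes from CBS reduction of the arylmethyl isopropenyl ketone with the (S)-oxazaborolidine and is carried as its TBS ether; no later step touches it.

Key step: step 13

Remark: flavone numbering (O1, C2, C3, C4, C4a, C5–C8, C8a; ring B primed; side chain C1''–C4'') is used also for the pyranone precursors, and R at C2'' follows from O > isopropenyl > CH2Ar > H, which O-silylation does not change.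

**Route**

Step 1
Reactants: 1 kojic acid
Product: 2 2-(chloromethyl)-5-hydroxy-4H-pyran-4-one (chlorokojic acid)
Conditions: SOCl2, CH2Cl2, rt
Reagents that add atoms: thionyl chloride, O=S(Cl)Cl
Why: Chlorodehydroxylation of the primary alcohol through its chlorosulfite, with the enolic 5-OH (a vinylogous acid) left untouched.

Step 2
Reactants: 2 chlorokojic acid
Product: 3 5-hydroxy-2-methyl-4H-pyran-4-one (allomaltol)
Conditions: Zn dust, conc. HCl, H2O, 70 °C
Reagents that add atoms: none
Why: Dissolving-metal reductive dehalogenation of the activated C–Cl bond, the classical route from chlorokojic acid to allomaltol.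

Step 3
Reactants: 3 allomaltol
Product: 4 2-bromo-3-hydroxy-6-methyl-4H-pyran-4-one
Conditions: NBS, MeCN, 0 °C → rt, dark
Reagents that add atoms: N-bromosuccinimide, O=C1CCC(=O)N1Br
Why: The enolic OH makes the adjacent ring carbon the nucleophilic β-carbon of an enol, so electrophilic bromination occurs there, as in the halogenation of kojic and pyromeconic acid.

Step 4
Reactants: 4 2-bromo-3-hydroxy-6-methyl-4H-pyran-4-one
Product: 5 2-bromo-3-(methoxymethoxy)-6-methyl-4H-pyran-4-one
Conditions: MOMCl, i-Pr2NEt, CH2Cl2, 0 °C → rt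
Reagents that add atoms: chloromethyl methyl ether, COCCl
Why: Williamson-type O-alkylation of the acidic enol gives a MOM acetal that withstands palladium coupling, lithium amide and acyl chloride with amine base and is removable with mild acid at the end.

Step 5
Reactants: 6 5-bromo-2-methoxyphenylacetic acid
Product: 8 2-(5-bromo-2-methoxyphenyl)-N-methoxy-N-methylacetamide, via acyl imidazolide 7 (not isolated)
Conditions: CDI, CH2Cl2, rt; then MeNH(OMe)·HCl, rt
Reagents that add atoms: N,O-dimethylhydroxylamine hydrochloride, CNOC.Cl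
Why: Carboxyl activation as the acyl imidazolide and aminolysis is a standard Weinreb amide synthesis.

Step 6
Reactants: 8 Weinreb amide; 9 isopropenylmagnesium bromide
Product: 10 1-(5-bromo-2-methoxyphenyl)-3-methylbut-3-en-2-one
Conditions: THF, −20 → 0 °C; cold 1 M HCl quench
Reagents that add atoms: none
Why: Weinreb ketone synthesis, in which the chelated tetrahedral adduct survives until the quench so that over-addition is avoided, and the cold acidic quench keeps the released amine from adding to the enone.

Step 7
Reactants: 10 enone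
Product: 11 (2R)-1-(5-bromo-2-methoxyphenyl)-3-methylbut-3-en-2-ol
Conditions: (S)-2-methyl-CBS-oxazaborolidine (20 mol %), catecholborane, toluene, −78 °C; aq. NaOH work-up
Reagents that add atoms: none
Why: Corey–Bakshi–Shibata reduction in which the branched isopropenyl group acts as the large and the arylmethyl group as the small substituent, so the (S)-catalyst should deliver hydride to give the (R)-carbinol, while catecholborane at low temperature leaves the 1,1-disubstituted alkene unhydroborated.

Step 8
Reactants: 11 (R)-allylic alcohol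
Product: 12 {[(2R)-1-(5-bromo-2-methoxyphenyl)-3-methylbut-3-en-2-yl]oxy}(tert-butyl)dimethylsilane
Conditions: TBSCl, imidazole, DMF, rt
Reagents that add atoms: tert-butyldimethylsilyl chloride, CC(C)(C)[Si](C)(C)Cl
Why: Standard silylation of a secondary alcohol, giving an ether stable to the coupling, amide-base, acylation and alkylation steps that follow.

Step 9
Reactants: 12 aryl bromide
Product: 13 2-{3-[(2R)-2-(tert-butyldimethylsilyloxy)-3-methylbut-3-en-1-yl]-4-methoxyphenyl}-4,4,5,5-tetramethyl-1,3,2-dioxaborolane
Conditions: B2pin2, PdCl2(dppf) (5 mol %), KOAc, 1,4-dioxane, 85 °C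
Reagents that add atoms: bis(pinacolato)diboron, CC1(C)OB(OC1(C)C)B1OC(C)(C)C(C)(C)O1
Why: Miyaura borylation of an aryl bromide, which tolerates the silyl ether and the unactivated alkene.

Step 10
Reactants: 5 bromopyranone; 13 aryl boronate
Product: 14 2-{3-[(2R)-2-(tert-butyldimethylsilyloxy)-3-methylbut-3-en-1-yl]-4-methoxyphenyl}-3-(methoxymethoxy)-6-methyl-4H-pyran-4-one
Conditions: PdCl2(dppf) (5 mol %), K2CO3, 1,4-dioxane/H2O, 80 °C
Reagents that add atoms: none
Why: Suzuki–Miyaura coupling, in which the C–Br bond of the 3-alkoxy-4-pyranone behaves as a β-bromo enone that adds readily to zerovalent palladium, and the carbonate base spares the pyranone, MOM and TBS groups.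

Step 11
Reactants: 15 dimethyl methoxymalonate
Product: 16 methoxymalonic acid
Conditions: NaOH, H2O/MeOH, rt; then HCl, 0 °C, EtOAc extraction
Reagents that add atoms: sodium hydroxide, [Na+].[OH-]
Why: Saponification of both methyl esters followed by cold acidification gives the malonic acid, which does not decarboxylate at this temperature.

Step 12
Reactants: 16 methoxymalonic acid
Product: 17 methoxymalonyl dichloride
Conditions: (COCl)2, DMF (cat.), CH2Cl2, 0 °C → rt; volatiles removed, used at once
Reagents that add atoms: oxalyl chloride, O=C(Cl)C(=O)Cl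
Why: Acid chloride formation through Vilsmeier-type activation, as used for alkylmalonyl dichlorides, with the product taken on fresh to limit self-condensation.

Step 13
Reactants: 14 methylpyranone; 17 methoxymalonyl dichloride
Product: 20 2-{3-[(2R)-2-(tert-butyldimethylsilyloxy)-3-methylbut-3-en-1-yl]-4-methoxyphenyl}-5,7-dihydroxy-6-methoxy-3-(methoxymethoxy)-4H-chromen-4-one, via silyl dienol ether 18 (not isolated), via keto acyl chloride 19 (not isolated)
Conditions: LiN(SiMe3)2 (1.05 equiv), THF, −78 °C; Me3SiCl (1.2 equiv); added to 17 (1.3 equiv), THF, −78 → −20 °C; i-Pr2NEt (3 equiv), −20 °C → rt; NaHCO3, MeOH/H2O work-up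
Reagents that add atoms: none
Why: Proposed new method: the lithium amide removes a proton from the 6-methyl group (vinylogous to the C4 carbonyl) and O-silylation gives the 2-methylene-2H-pyran 18, whose exocyclic carbon (future C8) attacks one acyl chloride of 17 because this regenerates an aromatic 4-silyloxypyrylium ion, which sheds Me3SiCl to leave pyranone 19 with the C8–C7 bond made. Hünig's base then removes HCl from the remaining α-methoxy acyl chloride to give a methoxy-substituted acylketene, and with the C7 ketone enolised towards C8 the C4a=C8a, C8=C7 and C6=C5 double bonds form a dienylketene that closes ring A by thermal disrotatory 6π-electrocyclisation (in the polar limit a 6-(enolendo)-exo-trig C-acylation of the nucleophilic pyranone carbon C4a), making the C4a–C5 bond, after which the cyclohexadienone tautomerises to the 5,7-dihydroxy-6-methoxy arene. The closest known reaction types are the C-acylation of methylenepyran anhydrobases and silyl dienol ethers by acid chlorides, the cyclocondensation of malonyl dichlorides or (chlorocarbonyl)ketenes with 1,3-dinucleophiles, and dienylketene electrocyclisation to phenols as in the Danheiser benzannulation; the whole mirrors the Claisen folding of a polyketide chain. No stereocentre is created, and the silylated C2'' carbinol lies far from every basic or electrophilic site. The step needs C- rather than O-acylation at both ends: the first is secured by the soft exocyclic carbon of 18, the second by geometry, since from C5 only C4a can be reached through a six-membered array (the C7 enol oxygen would close a four-membered and the C4 carbonyl oxygen an eight-membered ring), while double intermolecular acylation is held back by adding 18 to an excess of 17 at high dilution. Since both acyl ends of 17 are identical and the ring oxygen is fixed beforehand, only one orientation of the annulation exists and the 6-OMe/8-OMe isomer problem of phloroglucinol-based flavone syntheses cannot occur.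

Step 14
Reactants: 20 5,7-dihydroxyflavone
Product: 21 2-{3-[(2R)-2-(tert-butyldimethylsilyloxy)-3-methylbut-3-en-1-yl]-4-methoxyphenyl}-5-hydroxy-6-methoxy-3,7-bis(methoxymethoxy)-4H-chromen-4-one
Conditions: MOMCl (1.1 equiv), i-Pr2NEt, CH2Cl2, 0 °C
Reagents that add atoms: chloromethyl methyl ether, COCCl
Why: The 7-OH is the more acidic, unhindered phenol whereas the 5-OH is hydrogen-bonded to the C4 carbonyl and flanked by the 6-OMe group, so one equivalent of MOMCl should alkylate O7 only (chelation-controlled differentiation as usual for 5,7-dihydroxyflavones).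

Step 15
Reactants: 21 5-hydroxyflavone
Product: 22 2-{3-[(2R)-2-(tert-butyldimethylsilyloxy)-3-methylbut-3-en-1-yl]-4-methoxyphenyl}-5,6-dimethoxy-3,7-bis(methoxymethoxy)-4H-chromen-4-one
Conditions: MeI (excess), K2CO3, DMF, 40 °C
Reagents that add atoms: iodomethane, CI
Why: With O7 blocked, Williamson methylation of the chelated 5-OH under forcing but non-acidic conditions is standard in polymethoxyflavone work and leaves the acetals and the silyl ether intact.

Step 16
Reactants: 22 fully protected flavonol
Product: 23 3,7-dihydroxy-2-{3-[(2R)-2-hydroxy-3-methylbut-3-en-1-yl]-4-methoxyphenyl}-5,6-dimethoxy-4H-chromen-4-one (target)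
Conditions: HCl (1.25 M in MeOH), 0 °C → rt
Reagents that add atoms: none
Why: Acid-catalysed methanolysis cleaves both MOM acetals and the secondary TBS ether in one operation, while the alkene (deactivated towards protonation by the adjacent carbinol oxygen) and the stereocentre (not ionised by dilute acid) should stay intact.

**Compound list**

1 | kojic acid, 5-hydroxy-2-(hydroxymethyl)-4H-pyran-4-one | O=c1cc(CO)occ1O | starting material
2 | 2-(chloromethyl)-5-hydroxy-4H-pyran-4-one | O=c1cc(CCl)occ1O | intermediate
3 | 5-hydroxy-2-methyl-4H-pyran-4-one (allomaltol) | Cc1cc(=O)c(O)co1 | intermediate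
4 | 2-bromo-3-hydroxy-6-methyl-4H-pyran-4-one | Cc1cc(=O)c(O)c(Br)o1 | intermediate
5 | 2-bromo-3-(methoxymethoxy)-6-methyl-4H-pyran-4-one | COCOc1c(Br)oc(C)cc1=O | intermediate
6 | 5-bromo-2-methoxyphenylacetic acid | COc1ccc(Br)cc1CC(=O)O | starting material
7 | 2-(5-bromo-2-methoxyphenyl)-1-(imidazol-1-yl)ethanone (acyl imidazolide, not isolated) | COc1ccc(Br)cc1CC(=O)n1ccnc1 | intermediate
8 | 2-(5-bromo-2-methoxyphenyl)-N-methoxy-N-methylacetamide | COc1ccc(Br)cc1CC(=O)N(C)OC | intermediate
9 | isopropenylmagnesium bromide | C=C(C)[Mg]Br | starting material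
10 | 1-(5-bromo-2-methoxyphenyl)-3-methylbut-3-en-2-one | C=C(C)C(=O)Cc1cc(Br)ccc1OC | intermediate
11 | (2R)-1-(5-bromo-2-methoxyphenyl)-3-methylbut-3-en-2-ol | C=C(C)[C@H](O)Cc1cc(Br)ccc1OC | intermediate
12 | {[(2R)-1-(5-bromo-2-methoxyphenyl)-3-methylbut-3-en-2-yl]oxy}(tert-butyl)dimethylsilane | C=C(C)[C@H](O[Si](C)(C)C(C)(C)C)Cc1cc(Br)ccc1OC | intermediate
13 | 2-{3-[(2R)-2-(tert-butyldimethylsilyloxy)-3-methylbut-3-en-1-yl]-4-methoxyphenyl}-4,4,5,5-tetramethyl-1,3,2-dioxaborolane | C=C(C)[C@H](O[Si](C)(C)C(C)(C)C)Cc1cc(B2OC(C)(C)C(C)(C)O2)ccc1OC | intermediate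
14 | 2-{3-[(2R)-2-(tert-butyldimethylsilyloxy)-3-methylbut-3-en-1-yl]-4-methoxyphenyl}-3-(methoxymethoxy)-6-methyl-4H-pyran-4-one | C=C(C)[C@H](O[Si](C)(C)C(C)(C)C)Cc1cc(-c2oc(C)cc(=O)c2OCOC)ccc1OC | intermediate
15 | dimethyl methoxymalonate | COC(C(=O)OC)C(=O)OC | starting material
16 | methoxymalonic acid | COC(C(=O)O)C(=O)O | intermediate
17 | methoxymalonyl dichloride | COC(C(=O)Cl)C(=O)Cl | intermediate
18 | silyl dienol ether of 14: the 6-methylidene-4-(trimethylsilyloxy)-6H-pyran bearing the 2-aryl and 3-(methoxymethoxy) groups (not isolated) | C=C(C)[C@H](O[Si](C)(C)C(C)(C)C)Cc1cc(C2=C(OCOC)C(O[Si](C)(C)C)=CC(=C)O2)ccc1OC | intermediate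
19 | 4-[6-aryl-5-(methoxymethoxy)-4-oxo-4H-pyran-2-yl]-2-methoxy-3-oxobutanoyl chloride, aryl as in 14, methoxy-bearing carbon of undefined configuration (not isolated) | C=C(C)[C@H](O[Si](C)(C)C(C)(C)C)Cc1cc(-c2oc(CC(=O)C(OC)C(=O)Cl)cc(=O)c2OCOC)ccc1OC | intermediate
20 | 2-{3-[(2R)-2-(tert-butyldimethylsilyloxy)-3-methylbut-3-en-1-yl]-4-methoxyphenyl}-5,7-dihydroxy-6-methoxy-3-(methoxymethoxy)-4H-chromen-4-one | C=C(C)[C@H](O[Si](C)(C)C(C)(C)C)Cc1cc(-c2oc3cc(O)c(OC)c(O)c3c(=O)c2OCOC)ccc1OC | intermediate
21 | 2-{3-[(2R)-2-(tert-butyldimethylsilyloxy)-3-methylbut-3-en-1-yl]-4-methoxyphenyl}-5-hydroxy-6-methoxy-3,7-bis(methoxymethoxy)-4H-chromen-4-one | C=C(C)[C@H](O[Si](C)(C)C(C)(C)C)Cc1cc(-c2oc3cc(OCOC)c(OC)c(O)c3c(=O)c2OCOC)ccc1OC | intermediate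
22 | 2-{3-[(2R)-2-(tert-butyldimethylsilyloxy)-3-methylbut-3-en-1-yl]-4-methoxyphenyl}-5,6-dimethoxy-3,7-bis(methoxymethoxy)-4H-chromen-4-one | C=C(C)[C@H](O[Si](C)(C)C(C)(C)C)Cc1cc(-c2oc3cc(OCOC)c(OC)c(OC)c3c(=O)c2OCOC)ccc1OC | intermediate
23 | 3,7-dihydroxy-2-{3-[(2R)-2-hydroxy-3-methylbut-3-en-1-yl]-4-methoxyphenyl}-5,6-dimethoxy-4H-chromen-4-one | C=C(C)[C@H](O)Cc1cc(-c2oc3cc(O)c(OC)c(OC)c3c(=O)c2O)ccc1OC | target

**Step count**
Total: 16 steps. Longest linear sequence: 10 steps (6 → 23 through steps 5–10 and 13–16).

**Steps most likely to fail**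

1. Step 13 (Proposed new method). After the first C-acylation the tethered acyl chloride or acylketene may fail to close onto C4a; it may dimerise or be trapped by a second dienol ether or another enol, giving open-chain or oligomeric keto acyl products. Protonation of the dienol ether before acylation is the other leak. The fallback uses known chemistry, buys ring A as an arene and closes ring C last; it sets out from aryl bromide 12 and comes back at target 23.
   - Bromine–lithium exchange of 12 (n-BuLi, THF, −78 °C) and formylation with DMF would give 3-[(2R)-2-(tert-butyldimethylsilyloxy)-3-methylbut-3-en-1-yl]-4-methoxybenzaldehyde F1.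
   - Purchased 1-(2,4-dihydroxy-6-methoxyphenyl)ethanone F2 would be allylated at its non-chelated hydroxyl (allyl bromide, K2CO3, acetone) to 1-[4-(allyloxy)-2-hydroxy-6-methoxyphenyl]ethanone F3.
   - Elbs persulfate oxidation (K2S2O8, aq. NaOH; then HCl, heat) would hydroxylate F3 para to the free phenol, giving 1-[4-(allyloxy)-3,6-dihydroxy-2-methoxyphenyl]ethanone F4.
   - Methylation of the non-chelated hydroxyl (Me2SO4, one equivalent, K2CO3, acetone) would give 1-[4-(allyloxy)-6-hydroxy-2,3-dimethoxyphenyl]ethanone F5.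
   - Claisen–Schmidt condensation of F5 with F1 (KOH, EtOH, rt) would give (E)-1-[4-(allyloxy)-6-hydroxy-2,3-dimethoxyphenyl]-3-{3-[(2R)-2-(tert-butyldimethylsilyloxy)-3-methylbut-3-en-1-yl]-4-methoxyphenyl}prop-2-en-1-one F6.
   - Algar–Flynn–Oyamada oxidation (H2O2, NaOH, MeOH, 0 °C) would close ring C to 7-(allyloxy)-2-{3-[(2R)-2-(tert-butyldimethylsilyloxy)-3-methylbut-3-en-1-yl]-4-methoxyphenyl}-3-hydroxy-5,6-dimethoxy-4H-chromen-4-one F7. Aurone formation is the known competing path of 6'-methoxychalcones and would have to be separated.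
   - n-Bu4NF in THF would free the side-chain alcohol to give 7-(allyloxy)-3-hydroxy-2-{3-[(2R)-2-hydroxy-3-methylbut-3-en-1-yl]-4-methoxyphenyl}-5,6-dimethoxy-4H-chromen-4-one F8, and deallylation with Pd(PPh3)4 and morpholine in THF would give 23.

2. Step 7. Facial discrimination may be poor because the catalyst must tell an isopropenyl from an arylmethyl flank, and hydroboration of the alkene may compete, so the optical purity of the only stereocentre may be low.

3. Step 16. Once the allylic alcohol is free in protic acid, ionisation or alkene protonation may set in (solvolysis, hydride shift to the isopropyl ketone, erosion of optical purity) before both MOM acetals are gone. The fallback separates the two events so that the allylic oxygen stays silylated while acid is present; it sets out from 22 and comes back at 23. Aprotic cleavage of both MOM acetals (ZnBr2, n-PrSH, CH2Cl2, 0 °C) would give 2-{3-[(2R)-2-(tert-butyldimethylsilyloxy)-3-methylbut-3-en-1-yl]-4-methoxyphenyl}-3,7-dihydroxy-5,6-dimethoxy-4H-chromen-4-one F9, and buffered fluoride (n-Bu4NF, AcOH, THF, rt) would then give 23.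

**Further compounds**

F1 | step 13 | 3-[(2R)-2-(tert-butyldimethylsilyloxy)-3-methylbut-3-en-1-yl]-4-methoxybenzaldehyde | C=C(C)[C@H](O[Si](C)(C)C(C)(C)C)Cc1cc(C=O)ccc1OC
F2 | step 13 | 1-(2,4-dihydroxy-6-methoxyphenyl)ethanone (purchased) | CC(=O)c1c(O)cc(O)cc1OC
F3 | step 13 | 1-[4-(allyloxy)-2-hydroxy-6-methoxyphenyl]ethanone | CC(=O)c1c(O)cc(OCC=C)cc1OC
F4 | step 13 | 1-[4-(allyloxy)-3,6-dihydroxy-2-methoxyphenyl]ethanone | CC(=O)c1c(O)cc(OCC=C)c(O)c1OC
F5 | step 13 | 1-[4-(allyloxy)-6-hydroxy-2,3-dimethoxyphenyl]ethanone | CC(=O)c1c(O)cc(OCC=C)c(OC)c1OC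
F6 | step 13 | (E)-1-[4-(allyloxy)-6-hydroxy-2,3-dimethoxyphenyl]-3-{3-[(2R)-2-(tert-butyldimethylsilyloxy)-3-methylbut-3-en-1-yl]-4-methoxyphenyl}prop-2-en-1-one | C=C(C)[C@H](O[Si](C)(C)C(C)(C)C)Cc1cc(/C=C/C(=O)c2c(O)cc(OCC=C)c(OC)c2OC)ccc1OC
F7 | step 13 | 7-(allyloxy)-2-{3-[(2R)-2-(tert-butyldimethylsilyloxy)-3-methylbut-3-en-1-yl]-4-methoxyphenyl}-3-hydroxy-5,6-dimethoxy-4H-chromen-4-one | C=C(C)[C@H](O[Si](C)(C)C(C)(C)C)Cc1cc(-c2oc3cc(OCC=C)c(OC)c(OC)c3c(=O)c2O)ccc1OC
F8 | step 13 | 7-(allyloxy)-3-hydroxy-2-{3-[(2R)-2-hydroxy-3-methylbut-3-en-1-yl]-4-methoxyphenyl}-5,6-dimethoxy-4H-chromen-4-one | C=C(C)[C@H](O)Cc1cc(-c2oc3cc(OCC=C)c(OC)c(OC)c3c(=O)c2O)ccc1OC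
F9 | step 16 | 2-{3-[(2R)-2-(tert-butyldimethylsilyloxy)-3-methylbut-3-en-1-yl]-4-methoxyphenyl}-3,7-dihydroxy-5,6-dimethoxy-4H-chromen-4-one | C=C(C)[C@H](O[Si](C)(C)C(C)(C)C)Cc1cc(-c2oc3cc(O)c(OC)c(OC)c3c(=O)c2O)ccc1OC
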